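Ring B is not coupled to ring A but grown on its ether oxygen. The route rests on cutting the C1'–C6' and C3'–C4' bonds of ring B. Its ether carbon C1' and phenol carbon C2' are neighbours, with the methyl on C4' and the hydroxymethyl carbon on C6'. That is the pattern an α-aryloxy methyl ketone (C1'–C2'–C3') leaves on condensing with a 4-oxo-2-ynoate (C4'–C5'–C6'). One base-mediated Michael–aldol–dehydration cascade forges both bonds, closes ring B and delivers it as the phenol with the C6' ester in place. The precursor is the ring-A aryloxyacetone carrying the silyl-protected (S)-carbinol and a tert-butyl ester, unveiled from a 2-methylallyl ether by ozonolysis.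

Key step: step 11

Conventions: ring A is numbered C1 (carboxyl carbon), C2 (OMe), C3 (side chain), C6 (ether oxygen). Ring B carries primes: C1' (ether carbon), C2' (OH), C4' (CH3), C6' (CH2OH). The (S) descriptor was re-derived from the target SMILES (O > aryl > CH2 > H) and is used throughout. Equivalents are proposed values.

Assumption (remark on the chemistry): the transient ozonide 11 and Michael adduct 18 are written without defining their new, non-persistent stereocentre.

Design points:
- The methyl-to-tert-butyl ester exchange is done at the ketone stage, before any stereocentre or silyl ether exists.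
- The acetonyl ether is carried as a 2-methylallyl ether, so only one ketone is present during the asymmetric reduction and no separate phenol protecting group is needed.
- The tert-butyl ester is removed at the end under buffered aprotic conditions while the benzylic oxygen is still silylated.

Step 1
Reactants: 1 methyl 2,6-dihydroxybenzoate; 2 3-methylbutanoyl chloride
Product: 3 methyl 2,6-dihydroxy-3-(3-methylbutanoyl)benzoate
Conditions: AlCl3 (3.5 equiv), ClCH2CH2Cl, 0 to 60 °C; aq. HCl work-up
Reagents that add atoms: none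
Why: Friedel–Crafts acylation (in part via O-acylation and Fries rearrangement) should go to C3, which is ortho to one hydroxyl and para to the other, C3 and C5 being equivalent by symmetry and the first acyl group deactivating the ring towards a second.

Step 2
Reactants: 3 methyl 2,6-dihydroxy-3-(3-methylbutanoyl)benzoate; 4 3-chloro-2-methylprop-1-ene
Product: 5 methyl 2-hydroxy-3-(3-methylbutanoyl)-6-[(2-methylprop-2-en-1-yl)oxy]benzoate
Conditions: K2CO3 (1.1 equiv), NaI (10 mol%), acetone, reflux
Reagents that add atoms: none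
Why: Williamson etherification should alkylate O6 only, because the C6 hydroxyl (para to the new ketone) is the more acidic and less hindered phenol, whereas the C2 hydroxyl is locked in a strong hydrogen bond to the ketone and flanked by two carbonyl substituents.

Step 3
Reactants: 5 methyl 2-hydroxy-3-(3-methylbutanoyl)-6-[(2-methylprop-2-en-1-yl)oxy]benzoate
Product: 6 methyl 2-methoxy-3-(3-methylbutanoyl)-6-[(2-methylprop-2-en-1-yl)oxy]benzoate
Conditions: MeI (3 equiv), K2CO3 (3 equiv), DMF, 50 °C
Reagents that add atoms: iodomethane, CI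
Why: Williamson O-methylation of the remaining chelated phenol needs excess reagent in a warm dipolar solvent but has no competing nucleophilic site.

Step 4
Reactants: 6 methyl 2-methoxy-3-(3-methylbutanoyl)-6-[(2-methylprop-2-en-1-yl)oxy]benzoate
Product: 7 2-methoxy-3-(3-methylbutanoyl)-6-[(2-methylprop-2-en-1-yl)oxy]benzoic acid
Conditions: NaOH (aq.), MeOH, reflux; then HCl to pH 2
Reagents that add atoms: sodium hydroxide, [Na+].[OH-]
Why: Saponification (BAc2) of a 2,6-dialkoxybenzoate is slow but routine at reflux and is placed here because the molecule still has no stereocentre, silyl ether or base-sensitive group.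

Step 5
Reactants: 7 2-methoxy-3-(3-methylbutanoyl)-6-[(2-methylprop-2-en-1-yl)oxy]benzoic acid
Product: 8 tert-butyl 2-methoxy-3-(3-methylbutanoyl)-6-[(2-methylprop-2-en-1-yl)oxy]benzoate
Conditions: tert-butyl 2,2,2-trichloroacetimidate (2.5 equiv), toluene, rt to 50 °C
Reagents that add atoms: tert-butyl 2,2,2-trichloroacetimidate, CC(C)(C)OC(=N)C(Cl)(Cl)Cl
Why: Alkylative esterification with a trichloroacetimidate works through protonation of the imidate by the acid and capture of the tert-butyl cation by the carboxylate, so the hindered carbonyl carbon is never attacked and no strong acid meets the 2-methylallyl ether.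

Step 6
Reactants: 8 tert-butyl 2-methoxy-3-(3-methylbutanoyl)-6-[(2-methylprop-2-en-1-yl)oxy]benzoate
Product: 9 tert-butyl 3-[(1S)-1-hydroxy-3-methylbutyl]-2-methoxy-6-[(2-methylprop-2-en-1-yl)oxy]benzoate
Conditions: (R)-2-methyl-CBS-oxazaborolidine (20 mol%), catecholborane (1.8 equiv), toluene, −78 to −40 °C; MeOH quench, aq. NaOH wash
Reagents that add atoms: none
Why: In this Corey–Bakshi–Shibata reduction the aryl ring acts as the large and the isobutyl chain as the small substituent, so the (R)-oxazaborolidine should deliver hydride to the Re face and set the (S)-carbinol, while catecholborane at low temperature neither hydroborates the 1,1-disubstituted alkene nor touches the tert-butyl ester.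

Step 7
Reactants: 9 tert-butyl 3-[(1S)-1-hydroxy-3-methylbutyl]-2-methoxy-6-[(2-methylprop-2-en-1-yl)oxy]benzoate
Product: 10 tert-butyl 3-[(1S)-1-{[tert-butyl(dimethyl)silyl]oxy}-3-methylbutyl]-2-methoxy-6-[(2-methylprop-2-en-1-yl)oxy]benzoate
Conditions: TBSCl (1.5 equiv), imidazole (3 equiv), DMAP (cat.), DMF, rt to 40 °C
Reagents that add atoms: tert-butyldimethylsilyl chloride, CC(C)(C)[Si](C)(C)Cl
Why: Imidazole-promoted silylation of the secondary benzylic alcohol runs under basic conditions that cannot ionise the carbinol, and the silyl ether is inert to ozone, carbonate and borohydride in the steps that follow.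

Step 8
Reactants: 10 tert-butyl 3-[(1S)-1-{[tert-butyl(dimethyl)silyl]oxy}-3-methylbutyl]-2-methoxy-6-[(2-methylprop-2-en-1-yl)oxy]benzoate
Product: 12 tert-butyl 3-[(1S)-1-{[tert-butyl(dimethyl)silyl]oxy}-3-methylbutyl]-2-methoxy-6-(2-oxopropoxy)benzoate, via ozonide 11 (not isolated)
Conditions: O3, CH2Cl2, −78 °C (Sudan Red 7B end-point); then Me2S, −78 °C to rt
Reagents that add atoms: ozone, [O-][O+]=O
Why: Ozonolysis (Criegee mechanism) should cleave the 1,1-disubstituted alkene far faster than ozone attacks the alkoxyarene, and reductive cleavage of the ozonide unveils the aryloxyacetone under neutral conditions that spare the ketone–ester pair.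

Step 9
Reactants: 13 ethyl prop-2-ynoate; 14 acetaldehyde
Product: 16 ethyl 4-hydroxypent-2-ynoate (racemic), via ethyl 3-lithioprop-2-ynoate 15 (not isolated)
Conditions: n-BuLi, THF, −78 °C; then MeCHO, −78 °C; AcOH quench
Reagents that add atoms: none
Why: Addition of a lithium acetylide to an aldehyde is reliable here because lithiated ethyl propiolate is stable below −70 °C, and the new carbinol centre is irrelevant since it is oxidised in the next step.

Step 10
Reactants: 16 ethyl 4-hydroxypent-2-ynoate (racemic)
Product: 17 ethyl 4-oxopent-2-ynoate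
Conditions: Dess–Martin periodinane, CH2Cl2, 0 °C to rt
Reagents that add atoms: none
Why: Dess–Martin oxidation converts the secondary propargylic alcohol into the ynone under non-basic conditions that this base-sensitive acceptor should survive.

Step 11
Reactants: 12 tert-butyl 3-[(1S)-1-{[tert-butyl(dimethyl)silyl]oxy}-3-methylbutyl]-2-methoxy-6-(2-oxopropoxy)benzoate; 17 ethyl 4-oxopent-2-ynoate
Product: 19 tert-butyl 6-[2-(ethoxycarbonyl)-6-hydroxy-4-methylphenoxy]-3-[(1S)-1-{[tert-butyl(dimethyl)silyl]oxy}-3-methylbutyl]-2-methoxybenzoate, via Michael adduct 18 (not isolated)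
Conditions: Cs2CO3 (2 equiv), DMF, Ar, 0 °C, 17 (1.3 equiv) added slowly, to rt; then 60 °C; aq. NH4Cl
Reagents that add atoms: none
Why: Proposed new method: carbonate reversibly forms the thermodynamic enolate of 12 at the aryloxy-bearing carbon C1' (an α-aryloxy group acidifies a ketone α-position by several pKa units relative to the methyl side), which adds in Michael fashion to the alkyne carbon of 17 that is β to the ketone and carries the ester, forging C1'–C6' and giving ene-dione 18, held under base as a vinylogous diketonate so that its E and Z isomers equilibrate; the C3' methyl-ketone enolate then closes onto the C4' ketone, water is lost by E1cB and the resulting cyclohexadienone tautomerises irreversibly to the C2' phenol. The closest known reaction type is the base-mediated [3+3] Michael–aldol benzannulation of 1,3-disubstituted acetones or β-keto esters with conjugated ynones, together with the classical conversion of 2-methylpyrylium pseudobases (2-ene-1,5-diones) into phenols, whereas an α-aryloxy methyl ketone paired with a 4-oxo-2-ynoate has not been shown. Ring B closes by a 6-(enolendo)-exo-trig aldol, a favoured mode. No stereocentre is created and the silyl-protected (S)-carbinol is remote from every enolisable position. The step needs three selectivities: Michael attack from C1' and not from C3' (secured by the acidifying aryloxy group under equilibrating conditions), attack at the ynoate carbon β to the ketone (the ketone is the stronger acceptor), and aldol in the C3'-to-C4' direction and not from the ynone-derived methyl onto C2' (C2' is shielded by the neighbouring carbon that bears the bulky aryloxy group with its ortho tert-butyl ester, whereas C4' is unhindered). The tert-butyl ester also retards 5-exo Dieckmann closure of the C1' enolate onto the ring-A ester.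

Step 12
Reactants: 19 tert-butyl 6-[2-(ethoxycarbonyl)-6-hydroxy-4-methylphenoxy]-3-[(1S)-1-{[tert-butyl(dimethyl)silyl]oxy}-3-methylbutyl]-2-methoxybenzoate
Product: 20 tert-butyl 3-[(1S)-1-{[tert-butyl(dimethyl)silyl]oxy}-3-methylbutyl]-6-[2-hydroxy-6-(hydroxymethyl)-4-methylphenoxy]-2-methoxybenzoate
Conditions: LiBH4 (4 equiv), MeOH (4 equiv), THF, 0 to 40 °C; aq. NH4Cl
Reagents that add atoms: none
Why: Lithium borohydride reduction should take the aryl ethyl ester to the benzylic alcohol, while the tert-butyl ester flanked by two ortho substituents is inert to this reagent and the phenol is merely deprotonated.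

Step 13
Reactants: 20 tert-butyl 3-[(1S)-1-{[tert-butyl(dimethyl)silyl]oxy}-3-methylbutyl]-6-[2-hydroxy-6-(hydroxymethyl)-4-methylphenoxy]-2-methoxybenzoate
Product: 22 6-[2-hydroxy-6-(hydroxymethyl)-4-methylphenoxy]-3-[(1S)-1-hydroxy-3-methylbutyl]-2-methoxybenzoic acid (target), via persilylated intermediate 21 (not isolated)
Conditions: TMSOTf (6 equiv), 2,6-lutidine (9 equiv), CH2Cl2, 0 °C to rt; then TBAF (excess), THF, rt; dilute HCl to pH 3–4 at 0 °C
Reagents that add atoms: none
Why: Silyl triflate-mediated cleavage of the tert-butyl ester (O-silylation of the ester carbonyl and loss of isobutene) should proceed under lutidine-buffered aprotic conditions while the benzylic oxygen is still a bulky, weakly basic silyl ether, which guards the (S)-carbinol against ionisation, and fluoride then removes all four silyl groups without acid.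

Compound list

1 | methyl 2,6-dihydroxybenzoate | COC(=O)c1c(O)cccc1O | starting material
2 | 3-methylbutanoyl chloride (isovaleryl chloride) | CC(C)CC(=O)Cl | starting material
3 | methyl 2,6-dihydroxy-3-(3-methylbutanoyl)benzoate | COC(=O)c1c(O)ccc(C(=O)CC(C)C)c1O | intermediate
4 | 3-chloro-2-methylprop-1-ene (methallyl chloride) | CC(=C)CCl | starting material
5 | methyl 2-hydroxy-3-(3-methylbutanoyl)-6-[(2-methylprop-2-en-1-yl)oxy]benzoate | COC(=O)c1c(OCC(C)=C)ccc(C(=O)CC(C)C)c1O | intermediate
6 | methyl 2-methoxy-3-(3-methylbutanoyl)-6-[(2-methylprop-2-en-1-yl)oxy]benzoate | COC(=O)c1c(OCC(C)=C)ccc(C(=O)CC(C)C)c1OC | intermediate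
7 | 2-methoxy-3-(3-methylbutanoyl)-6-[(2-methylprop-2-en-1-yl)oxy]benzoic acid | OC(=O)c1c(OCC(C)=C)ccc(C(=O)CC(C)C)c1OC | intermediate
8 | tert-butyl 2-methoxy-3-(3-methylbutanoyl)-6-[(2-methylprop-2-en-1-yl)oxy]benzoate | CC(C)(C)OC(=O)c1c(OCC(C)=C)ccc(C(=O)CC(C)C)c1OC | intermediate
9 | tert-butyl 3-[(1S)-1-hydroxy-3-methylbutyl]-2-methoxy-6-[(2-methylprop-2-en-1-yl)oxy]benzoate | CC(C)(C)OC(=O)c1c(OCC(C)=C)ccc([C@@H](O)CC(C)C)c1OC | intermediate
10 | tert-butyl 3-[(1S)-1-{[tert-butyl(dimethyl)silyl]oxy}-3-methylbutyl]-2-methoxy-6-[(2-methylprop-2-en-1-yl)oxy]benzoate | CC(C)(C)OC(=O)c1c(OCC(C)=C)ccc([C@@H](O[Si](C)(C)C(C)(C)C)CC(C)C)c1OC | intermediate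
11 | ozonide: tert-butyl 3-[(1S)-1-{[tert-butyl(dimethyl)silyl]oxy}-3-methylbutyl]-2-methoxy-6-[(3-methyl-1,2,4-trioxolan-3-yl)methoxy]benzoate (epimers at the trioxolane carbon) | CC(C)(C)OC(=O)c1c(OCC2(C)OCOO2)ccc([C@@H](O[Si](C)(C)C(C)(C)C)CC(C)C)c1OC | intermediate (not isolated)
12 | tert-butyl 3-[(1S)-1-{[tert-butyl(dimethyl)silyl]oxy}-3-methylbutyl]-2-methoxy-6-(2-oxopropoxy)benzoate | COc1c([C@@H](O[Si](C)(C)C(C)(C)C)CC(C)C)ccc(OCC(C)=O)c1C(=O)OC(C)(C)C | intermediate (key-step precursor)
13 | ethyl prop-2-ynoate (ethyl propiolate) | C#CC(=O)OCC | starting material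
14 | acetaldehyde | CC=O | starting material
15 | ethyl 3-lithioprop-2-ynoate | [Li]C#CC(=O)OCC | intermediate (not isolated)
16 | ethyl 4-hydroxypent-2-ynoate (racemic) | CCOC(=O)C#CC(C)O | intermediate
17 | ethyl 4-oxopent-2-ynoate | CCOC(=O)C#CC(C)=O | intermediate
18 | Michael adduct: tert-butyl 3-[(1S)-1-{[tert-butyl(dimethyl)silyl]oxy}-3-methylbutyl]-6-{[(4E)-4-(ethoxycarbonyl)-2,6-dioxohept-4-en-3-yl]oxy}-2-methoxybenzoate (epimers at C3 of the heptene chain) | COc1c([C@@H](O[Si](C)(C)C(C)(C)C)CC(C)C)ccc(OC(C(C)=O)/C(C(=O)OCC)=C\C(C)=O)c1C(=O)OC(C)(C)C | intermediate (not isolated)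
19 | tert-butyl 6-[2-(ethoxycarbonyl)-6-hydroxy-4-methylphenoxy]-3-[(1S)-1-{[tert-butyl(dimethyl)silyl]oxy}-3-methylbutyl]-2-methoxybenzoate | COc1c([C@@H](O[Si](C)(C)C(C)(C)C)CC(C)C)ccc(Oc2c(O)cc(C)cc2C(=O)OCC)c1C(=O)OC(C)(C)C | intermediate (key-step product)
20 | tert-butyl 3-[(1S)-1-{[tert-butyl(dimethyl)silyl]oxy}-3-methylbutyl]-6-[2-hydroxy-6-(hydroxymethyl)-4-methylphenoxy]-2-methoxybenzoate | COc1c([C@@H](O[Si](C)(C)C(C)(C)C)CC(C)C)ccc(Oc2c(O)cc(C)cc2CO)c1C(=O)OC(C)(C)C | intermediate
21 | trimethylsilyl 3-[(1S)-1-{[tert-butyl(dimethyl)silyl]oxy}-3-methylbutyl]-2-methoxy-6-{4-methyl-2-[(trimethylsilyl)oxy]-6-{[(trimethylsilyl)oxy]methyl}phenoxy}benzoate | COc1c([C@@H](O[Si](C)(C)C(C)(C)C)CC(C)C)ccc(Oc2c(O[Si](C)(C)C)cc(C)cc2CO[Si](C)(C)C)c1C(=O)O[Si](C)(C)C | intermediate (not isolated)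
22 | 6-[2-hydroxy-6-(hydroxymethyl)-4-methylphenoxy]-3-[(1S)-1-hydroxy-3-methylbutyl]-2-methoxybenzoic acid | COc1c([C@@H](O)CC(C)C)ccc(Oc2c(O)cc(C)cc2CO)c1C(=O)O | target

Total step count: 13. Longest linear sequence: 11 steps (steps 1–8, 11, 12, 13); the ynone 17 is made in a two-step side branch (steps 9–10).

Steps most likely to fail

1. Step 11 (Proposed new method). Several processes may go wrong. The closing aldol may run in the opposite sense, with the enolate of the ynone-derived methyl attacking C2', which would give a regioisomeric ring B. The Michael addition may start from the C3' methyl. The ynone may oligomerise under base faster than it is captured. The C1' enolate may close onto the ring-A ester. The fallback uses known chemistry, making the diaryl ether by SNAr instead of benzannulation; it sets out from 10 and comes back to the route at 20. The 2-methylallyl ether of 10 would be removed by π-allyl transfer (Pd(PPh3)4, morpholine, THF, rt) to give the phenol tert-butyl 3-[(1S)-1-{[tert-butyl(dimethyl)silyl]oxy}-3-methylbutyl]-6-hydroxy-2-methoxybenzoate F1. The ring-B partner would come from commercial 2-fluoro-5-methylphenol by O-benzylation (BnBr, K2CO3, DMF) to 2-(benzyloxy)-1-fluoro-4-methylbenzene F2. Fluorine-directed ortho-lithiation (LiTMP, THF, −78 °C) and DMF quench would then give 3-(benzyloxy)-2-fluoro-5-methylbenzaldehyde F3. SNAr of the phenoxide of F1 on the fluoride ortho to the formyl group of F3 (K2CO3, DMF, 90–110 °C) would give tert-butyl 6-[2-(benzyloxy)-6-formyl-4-methylphenoxy]-3-[(1S)-1-{[tert-butyl(dimethyl)silyl]oxy}-3-methylbutyl]-2-methoxybenzoate F4. NaBH4 (MeOH, 0 °C) would reduce the aldehyde to tert-butyl 6-[2-(benzyloxy)-6-(hydroxymethyl)-4-methylphenoxy]-3-[(1S)-1-{[tert-butyl(dimethyl)silyl]oxy}-3-methylbutyl]-2-methoxybenzoate F5. Hydrogenolysis of the aryl benzyl ether (H2, Pd/C, EtOAc) would deliver 20, from which step 13 follows unchanged.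

2. Step 13. Silyl triflate activation may ionise the benzylic C–O bond para to the aryloxy group, which would erode the configuration or cause elimination towards the styrene. The doubly ortho-flanked tert-butyl ester may also be cleaved incompletely. The fallback changes the carboxyl protection to a fluoride-labile ester so that the endgame needs no Lewis acid; it sets out from 7 and comes back at the target 22.
   - Mitsunobu esterification of 7 with 2-(trimethylsilyl)ethanol (PPh3, DIAD, THF; the acid acts as the nucleophile, so hindrance at the carbonyl does not matter) would give 2-(trimethylsilyl)ethyl 2-methoxy-3-(3-methylbutanoyl)-6-[(2-methylprop-2-en-1-yl)oxy]benzoate F6.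
   - The operations of steps 6 and 7 would give in turn the (S)-alcohol analogue of 9 F7 and the silyl ether analogue of 10 F8.
   - The operation of step 8 would give, via the ozonide analogue of 11 F9 (not isolated), the aryloxyacetone analogue of 12 F10.
   - The operation of step 11 would give, via the Michael adduct analogue of 18 F11 (not isolated), the benzannulation product analogue of 19 F12.
   - The operation of step 12 would give the diol analogue of 20 F13.
   - TBAF (THF, rt) would then remove the silyl ether and the silylethyl ester (fluoride-induced fragmentation with loss of ethene) in one acid-free operation to give 22.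
   - The price is a less hindered ring-A ester during the benzannulation.

3. Step 6. Hydride transfer to the hindered, electron-rich ketone may be slow, with reduced facial selectivity, and the 2-methylallyl group may be hydroborated if the temperature has to be raised. The fallback sets out from 8 and comes back at 9 without new intermediates. It is a Noyori asymmetric transfer hydrogenation with RuCl[(S,S)-TsDPEN](p-cymene) in HCO2H/Et3N (5:2) at rt to 40 °C. This is an outer-sphere Ru–H/N–H hydride transfer that involves no B–H species, leaves isolated alkenes alone and gives the (S)-alcohol with aryl alkyl ketones.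

Further compounds

F1 | step 11 | tert-butyl 3-[(1S)-1-{[tert-butyl(dimethyl)silyl]oxy}-3-methylbutyl]-6-hydroxy-2-methoxybenzoate | COc1c([C@@H](O[Si](C)(C)C(C)(C)C)CC(C)C)ccc(O)c1C(=O)OC(C)(C)C
F2 | step 11 | 2-(benzyloxy)-1-fluoro-4-methylbenzene | Cc1ccc(F)c(OCc2ccccc2)c1
F3 | step 11 | 3-(benzyloxy)-2-fluoro-5-methylbenzaldehyde | Cc1cc(C=O)c(F)c(OCc2ccccc2)c1
F4 | step 11 | tert-butyl 6-[2-(benzyloxy)-6-formyl-4-methylphenoxy]-3-[(1S)-1-{[tert-butyl(dimethyl)silyl]oxy}-3-methylbutyl]-2-methoxybenzoate | COc1c([C@@H](O[Si](C)(C)C(C)(C)C)CC(C)C)ccc(Oc2c(OCc3ccccc3)cc(C)cc2C=O)c1C(=O)OC(C)(C)C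
F5 | step 11 | tert-butyl 6-[2-(benzyloxy)-6-(hydroxymethyl)-4-methylphenoxy]-3-[(1S)-1-{[tert-butyl(dimethyl)silyl]oxy}-3-methylbutyl]-2-methoxybenzoate | COc1c([C@@H](O[Si](C)(C)C(C)(C)C)CC(C)C)ccc(Oc2c(OCc3ccccc3)cc(C)cc2CO)c1C(=O)OC(C)(C)C
F6 | step 13 | 2-(trimethylsilyl)ethyl 2-methoxy-3-(3-methylbutanoyl)-6-[(2-methylprop-2-en-1-yl)oxy]benzoate | C[Si](C)(C)CCOC(=O)c1c(OCC(C)=C)ccc(C(=O)CC(C)C)c1OC
F7 | step 13 | 2-(trimethylsilyl)ethyl 3-[(1S)-1-hydroxy-3-methylbutyl]-2-methoxy-6-[(2-methylprop-2-en-1-yl)oxy]benzoate | C[Si](C)(C)CCOC(=O)c1c(OCC(C)=C)ccc([C@@H](O)CC(C)C)c1OC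
F8 | step 13 | 2-(trimethylsilyl)ethyl 3-[(1S)-1-{[tert-butyl(dimethyl)silyl]oxy}-3-methylbutyl]-2-methoxy-6-[(2-methylprop-2-en-1-yl)oxy]benzoate | C[Si](C)(C)CCOC(=O)c1c(OCC(C)=C)ccc([C@@H](O[Si](C)(C)C(C)(C)C)CC(C)C)c1OC
F9 | step 13 | 2-(trimethylsilyl)ethyl 3-[(1S)-1-{[tert-butyl(dimethyl)silyl]oxy}-3-methylbutyl]-2-methoxy-6-[(3-methyl-1,2,4-trioxolan-3-yl)methoxy]benzoate (not isolated) | C[Si](C)(C)CCOC(=O)c1c(OCC2(C)OCOO2)ccc([C@@H](O[Si](C)(C)C(C)(C)C)CC(C)C)c1OC
F10 | step 13 | 2-(trimethylsilyl)ethyl 3-[(1S)-1-{[tert-butyl(dimethyl)silyl]oxy}-3-methylbutyl]-2-methoxy-6-(2-oxopropoxy)benzoate | C[Si](C)(C)CCOC(=O)c1c(OCC(C)=O)ccc([C@@H](O[Si](C)(C)C(C)(C)C)CC(C)C)c1OC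
F11 | step 13 | 2-(trimethylsilyl)ethyl 3-[(1S)-1-{[tert-butyl(dimethyl)silyl]oxy}-3-methylbutyl]-6-{[(4E)-4-(ethoxycarbonyl)-2,6-dioxohept-4-en-3-yl]oxy}-2-methoxybenzoate (not isolated) | C[Si](C)(C)CCOC(=O)c1c(OC(C(C)=O)/C(C(=O)OCC)=C\C(C)=O)ccc([C@@H](O[Si](C)(C)C(C)(C)C)CC(C)C)c1OC
F12 | step 13 | 2-(trimethylsilyl)ethyl 6-[2-(ethoxycarbonyl)-6-hydroxy-4-methylphenoxy]-3-[(1S)-1-{[tert-butyl(dimethyl)silyl]oxy}-3-methylbutyl]-2-methoxybenzoate | C[Si](C)(C)CCOC(=O)c1c(Oc2c(O)cc(C)cc2C(=O)OCC)ccc([C@@H](O[Si](C)(C)C(C)(C)C)CC(C)C)c1OC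
F13 | step 13 | 2-(trimethylsilyl)ethyl 3-[(1S)-1-{[tert-butyl(dimethyl)silyl]oxy}-3-methylbutyl]-6-[2-hydroxy-6-(hydroxymethyl)-4-methylphenoxy]-2-methoxybenzoate | C[Si](C)(C)CCOC(=O)c1c(Oc2c(O)cc(C)cc2CO)ccc([C@@H](O[Si](C)(C)C(C)(C)C)CC(C)C)c1OC
F0 | step 6 | none | none
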